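**Retrosynthetic overview**
1. The pyran ring is closed last, by a 6-endo-dig intramolecular oxa-Michael (1,6-conjugate) addition of the C-1 hydroxyl onto a 3-alkynyl-2-chlorocyclohexenone.
2. That ynenone comes from a Sonogashira coupling of two fragments of equal length: a 2-chloro-3-triflyloxycyclohexenone (fragment 1) and an (R)-configured dienyne (fragment 2).
3. Fragment 1: triflate ⇐ chloro-1,3-dione ⇐ epoxy ketone ⇐ enone; the cis-7,8-diol comes from OsO4 addition anti to the C-8a substituent of a 4-substituted 2-methylcyclohexenone.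
4. That cyclohexenone (the first ring) is closed by an intramolecular aldol condensation of a keto aldehyde, made by an organocatalytic Michael addition that sets C-8a.
5. Fragment 2: Evans methylation, Wittig, Takai iodo-olefination, Sonogashira. Ring order: carbocycle first, pyran last.

Assumption: the SMILES is taken literally, i.e. (7R,8R,8aR) in the bicycle and (5R) in the side chain; isochromene numbering (C-1, O-2, C-3 … C-8a) is used for positions, and TBDPS = tert-butyldiphenylsilyl.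

**Fragment 1 (steps 1–9)**

Step 1
Reactants: 1 3-[(tert-butyldiphenylsilyl)oxy]propanal; 2 pent-1-en-3-one
Product: 3 (2R)-2-{[(tert-butyldiphenylsilyl)oxy]methyl}-5-oxoheptanal
Conditions: (R)-2-(methoxydiphenylmethyl)pyrrolidine (5 mol%), ethyl 3,4-dihydroxybenzoate (20 mol%), neat, 4 °C
Reagents that add atoms: none
Why: Enamine-catalysed asymmetric Michael addition, in which the (R)-diarylprolinol ether shields one face of the E-enamine of 1 so that the vinyl ketone adds to give the (R) α-centre (future C-8a), under conditions mild enough to avoid β-elimination of the silyloxy group.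

Step 2
Reactants: 3 (2R)-2-{[(tert-butyldiphenylsilyl)oxy]methyl}-5-oxoheptanal
Product: 5 (4S)-4-{[(tert-butyldiphenylsilyl)oxy]methyl}-2-methylcyclohex-2-en-1-one, via aldol ketol 4 (not isolated)
Conditions: TsOH·H2O (10 mol%), toluene, 80 °C, Dean–Stark
Reagents that add atoms: none
Why: Robinson-type intramolecular aldol condensation, in which the more substituted enol of the ethyl ketone attacks the aldehyde (6-ring) and ketol 4 dehydrates to the conjugated enone, while the stereocentre ends up γ to the carbonyl and is kept (the descriptor becomes S only through CIP priorities).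

Step 3
Reactants: 5 (4S)-4-{[(tert-butyldiphenylsilyl)oxy]methyl}-2-methylcyclohex-2-en-1-one
Product: 6 (2R,3R,4R)-4-{[(tert-butyldiphenylsilyl)oxy]methyl}-2,3-dihydroxy-2-methylcyclohexan-1-one
Conditions: OsO4 (2 mol%), N-methylmorpholine N-oxide (1.5 equiv), citric acid, t-BuOH/H2O 1:1, rt
Reagents that add atoms: osmium tetroxide O=[Os](=O)(=O)=O (delivers both oxygens); N-methylmorpholine N-oxide C[N+]1([O-])CCOCC1 and water O (re-supply them on turnover)
Why: Upjohn syn-dihydroxylation of the trisubstituted enone from the face opposite the allylic silyloxymethyl group, which sets C-7 and C-8 cis to each other and trans to the C-8a substituent.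

Step 4
Reactants: 6 (2R,3R,4R)-4-{[(tert-butyldiphenylsilyl)oxy]methyl}-2,3-dihydroxy-2-methylcyclohexan-1-one
Product: 7 (3aR,4R,7aR)-4-{[(tert-butyldiphenylsilyl)oxy]methyl}-2,2,7a-trimethylhexahydro-1,3-benzodioxol-7-one (acetonide of 6)
Conditions: 2,2-dimethoxypropane, pyridinium p-toluenesulfonate (cat.), CH2Cl2, rt
Reagents that add atoms: 2,2-dimethoxypropane COC(C)(C)OC
Why: Acid-catalysed transketalisation ties the cis-diol up as a cis-fused acetonide, which blocks α-ketol rearrangement and makes the C-8 oxygen a poor β-leaving group in the base steps that follow.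

Step 5
Reactants: 7 acetonide ketone
Product: 8 (3aR,4R,7aR)-4-{[(tert-butyldiphenylsilyl)oxy]methyl}-2,2,7a-trimethyl-3a,7a-dihydro-1,3-benzodioxol-7(4H)-one (5,6-enone)
Conditions: 2-iodoxybenzoic acid (2.5 equiv), DMSO/toluene 1:2, 75 °C
Reagents that add atoms: none
Why: Nicolaou dehydrogenation with 2-iodoxybenzoic acid goes through the only possible enol (the other α-carbon is quaternary) and gives the enone without touching a stereocentre.

Step 6
Reactants: 8 5,6-enone
Product: 9 5,6-epoxide of 8 (oxirane oxygen anti to the silyloxymethyl group; the epoxide configuration is lost in step 7)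
Conditions: 30% aq. H2O2, NaOH (0.2 equiv), MeOH, 0 °C
Reagents that add atoms: hydrogen peroxide OO
Why: Weitz–Scheffer nucleophilic epoxidation, in which hydroperoxide adds to the β-carbon anti to the neighbouring substituent and the enolate closes the oxirane.

Step 7
Reactants: 9 epoxy ketone
Product: 10 (3aR,4R,7aR)-4-{[(tert-butyldiphenylsilyl)oxy]methyl}-2,2,7a-trimethyltetrahydro-1,3-benzodioxole-5,7-dione
Conditions: Pd(PPh3)4 (5 mol%), 1,2-bis(diphenylphosphino)ethane (5 mol%), toluene, 100 °C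
Reagents that add atoms: none
Why: Noyori isomerisation of an α,β-epoxy ketone to a β-diketone, by insertion of zerovalent palladium into the Cα–O bond, β-hydride elimination of the carbinol hydrogen and reductive elimination, with the three stereocentres not involved.

Step 8
Reactants: 10 1,3-dione
Product: 11 (3aR,4R,7aR)-6-chloro-5-hydroxy-4-{[(tert-butyldiphenylsilyl)oxy]methyl}-2,2,7a-trimethyl-3a,7a-dihydro-1,3-benzodioxol-7(4H)-one (enol form of the 6-chloro-5,7-dione)
Conditions: N-chlorosuccinimide (1.0 equiv), CH2Cl2, 0 °C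
Reagents that add atoms: N-chlorosuccinimide O=C1CCC(=O)N1Cl
Why: Electrophilic α-chlorination of the enolised 1,3-dione at its central carbon, where one equivalent stops at the fully enolised monochloride.

Step 9
Reactants: 11 chloro-dione
Product: 12 (3aR,4R,7aR)-6-chloro-4-{[(tert-butyldiphenylsilyl)oxy]methyl}-2,2,7a-trimethyl-7-oxo-3a,4,7,7a-tetrahydro-1,3-benzodioxol-5-yl trifluoromethanesulfonate
Conditions: Tf2O (1.1 equiv), Et3N (1.5 equiv), CH2Cl2, −78 °C
Reagents that add atoms: trifluoromethanesulfonic anhydride O=S(=O)(OS(=O)(=O)C(F)(F)F)C(F)(F)F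
Why: Enolate O-sulfonylation is expected at the oxygen next to the tertiary C–H carbon rather than the one flanked by the fully substituted, oxygen-bearing carbon (steric and inductive bias, as in 4,4-disubstituted cyclohexane-1,3-diones), giving the vinylogous acyl triflate with the C-6 ketone retained.

**Fragment 2 (steps 10–18)**

Step 10
Reactants: 13 (4R)-4-benzyl-1,3-oxazolidin-2-one; 14 butanoyl chloride
Product: 16 (4R)-4-benzyl-3-butanoyl-1,3-oxazolidin-2-one, via lithium oxazolidinide 15 (not isolated)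
Conditions: n-BuLi, THF, −78 °C; then 14, −78 → 0 °C
Reagents that add atoms: none
Why: N-acylation of the lithiated oxazolidinone by the acid chloride (nucleophilic acyl substitution) installs the Evans auxiliary.

Step 11
Reactants: 16 (4R)-4-benzyl-3-butanoyl-1,3-oxazolidin-2-one
Product: 18 (4R)-4-benzyl-3-[(2R)-2-methylbutanoyl]-1,3-oxazolidin-2-one, via sodium Z-enolate 17 (not isolated)
Conditions: NaN(SiMe3)2, THF, −78 °C; MeI, −78 → −40 °C
Reagents that add atoms: iodomethane CI
Why: Evans asymmetric alkylation, in which the chelated Z-enolate is methylated on the face opposite the benzyl group, so the (R)-auxiliary gives the (2R) centre (about 10:1, minor isomer removed by chromatography).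

Step 12
Reactants: 18 (4R)-4-benzyl-3-[(2R)-2-methylbutanoyl]-1,3-oxazolidin-2-one
Product: 19 (2R)-2-methylbutan-1-ol
Conditions: LiBH4, Et2O, MeOH (1 equiv), 0 °C
Reagents that add atoms: none
Why: Reductive cleavage of the imide at the exocyclic carbonyl gives the primary alcohol without epimerising the α-centre and returns auxiliary 13.

Step 13
Reactants: 19 (2R)-2-methylbutan-1-ol
Product: 21 ethyl (2E,4R)-2,4-dimethylhex-2-enoate, via (2R)-2-methylbutanal 20 (not isolated)
Conditions: (COCl)2, DMSO, CH2Cl2, −78 °C; Et3N; then Ph3P=C(CH3)CO2Et, −78 °C → rt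
Reagents that add atoms: ethyl 2-(triphenylphosphoranylidene)propanoate CCOC(=O)C(C)=P(c1ccccc1)(c1ccccc1)c1ccccc1
Why: Swern oxidation followed in the same flask by Wittig olefination, so the racemisation-prone α-branched aldehyde is trapped cold and the stabilised ylide gives the E-trisubstituted enoate.

Step 14
Reactants: 21 ethyl (2E,4R)-2,4-dimethylhex-2-enoate
Product: 22 (2E,4R)-2,4-dimethylhex-2-en-1-ol
Conditions: i-Bu2AlH (2.2 equiv), CH2Cl2, −78 °C; aq. potassium sodium tartrate
Reagents that add atoms: none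
Why: 1,2-Reduction of the conjugated ester by the aluminium hydride gives the allylic alcohol with the alkene geometry unchanged.

Step 15
Reactants: 22 (2E,4R)-2,4-dimethylhex-2-en-1-ol
Product: 23 (2E,4R)-2,4-dimethylhex-2-enal
Conditions: MnO2 (activated, excess), CH2Cl2, rt
Reagents that add atoms: none
Why: Chemoselective allylic oxidation on MnO2 gives the enal without over-oxidation or E/Z isomerisation.

Step 16
Reactants: 23 (2E,4R)-2,4-dimethylhex-2-enal
Product: 24 (1E,3E,5R)-1-iodo-3,5-dimethylhepta-1,3-diene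
Conditions: CHI3 (2 equiv), CrCl2 (6 equiv), THF, 0 °C → rt
Reagents that add atoms: iodoform IC(I)I
Why: Takai olefination, in which the gem-dichromium reagent from CHI3 and CrCl2 adds to the aldehyde and eliminates to the E-vinyl iodide.

Step 17
Reactants: 24 (1E,3E,5R)-1-iodo-3,5-dimethylhepta-1,3-diene
Product: 25 [(3E,5E,7R)-5,7-dimethylnona-3,5-dien-1-yn-1-yl]trimethylsilane
Conditions: HC≡CSiMe3, PdCl2(PPh3)2 (3 mol%), CuI (6 mol%), Et3N, THF, rt
Reagents that add atoms: ethynyltrimethylsilane C#C[Si](C)(C)C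
Why: Sonogashira coupling of the vinyl iodide proceeds with retention of the E geometry.

Step 18
Reactants: 25 [(3E,5E,7R)-5,7-dimethylnona-3,5-dien-1-yn-1-yl]trimethylsilane
Product: 26 (3E,5E,7R)-5,7-dimethylnona-3,5-dien-1-yne
Conditions: K2CO3 (cat.), MeOH, 0 °C → rt
Reagents that add atoms: none
Why: Methoxide-mediated protodesilylation frees the terminal alkyne, and the volatile dienyne is carried on as a solution.

**Coupling and endgame (steps 19–23)**

Step 19
Reactants: 12 enol triflate; 26 (3E,5E,7R)-5,7-dimethylnona-3,5-dien-1-yne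
Product: 27 (3aR,4R,7aR)-6-chloro-5-[(3E,5E,7R)-5,7-dimethylnona-3,5-dien-1-yn-1-yl]-4-{[(tert-butyldiphenylsilyl)oxy]methyl}-2,2,7a-trimethyl-3a,7a-dihydro-1,3-benzodioxol-7(4H)-one
Conditions: PdCl2(PPh3)2 (5 mol%), CuI (10 mol%), Et3N (3 equiv), THF (degassed), rt
Reagents that add atoms: none
Why: Sonogashira coupling, in which zerovalent palladium inserts into the activated β-C–OTf bond far faster than into the α-C–Cl bond and the copper acetylide of 26 transmetallates, leaving the diene geometry and all stereocentres untouched.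

Step 20
Reactants: 27 ynenone acetonide
Product: 28 (4R,5R,6R)-4-{[(tert-butyldiphenylsilyl)oxy]methyl}-2-chloro-3-[(3E,5E,7R)-5,7-dimethylnona-3,5-dien-1-yn-1-yl]-5,6-dihydroxy-6-methylcyclohex-2-en-1-one
Conditions: CF3CO2H/H2O 4:1, CH2Cl2, 0 °C → rt
Reagents that add atoms: none
Why: Acid hydrolysis of the isopropylidene acetal is done before any enol ether exists, and the TBDPS ether, ynenone and diene tolerate cold aqueous acid.

Step 21
Reactants: 28 diol
Product: 29 (1R,2R,6R)-6-{[(tert-butyldiphenylsilyl)oxy]methyl}-4-chloro-5-[(3E,5E,7R)-5,7-dimethylnona-3,5-dien-1-yn-1-yl]-2-hydroxy-2-methyl-3-oxocyclohex-4-en-1-yl acetate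
Conditions: Ac2O (1.5 equiv), pyridine, 4-(dimethylamino)pyridine (cat.), 0 °C → rt
Reagents that add atoms: acetic anhydride CC(=O)OC(C)=O
Why: Nucleophile-catalysed acylation takes the secondary C-8 hydroxyl only, because the tertiary α-ketol hydroxyl is too hindered.

Step 22
Reactants: 29 silyl ether acetate
Product: 30 (1R,2R,6R)-4-chloro-5-[(3E,5E,7R)-5,7-dimethylnona-3,5-dien-1-yn-1-yl]-2-hydroxy-6-(hydroxymethyl)-2-methyl-3-oxocyclohex-4-en-1-yl acetate
Conditions: HF·pyridine, pyridine/THF, 0 °C → rt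
Reagents that add atoms: none
Why: Fluoride cleavage of the Si–O bond under buffered, slightly acidic conditions leaves the acetate in place and avoids base-induced acyl migration or β-elimination.

Step 23
Reactants: 30 hydroxy ynenone
Product: 31 (7R,8R,8aR)-5-chloro-3-[(1E,3E,5R)-3,5-dimethylhepta-1,3-dien-1-yl]-7-hydroxy-7-methyl-6-oxo-6,7,8,8a-tetrahydro-1H-isochromen-8-yl acetate (target)
Conditions: AuCl(PPh3) (5 mol%), AgOSO2CF3 (5 mol%), CH2Cl2, rt
Reagents that add atoms: none
Why: Cationic monovalent gold activates the alkyne for a 6-endo-dig intramolecular oxa-Michael-type (1,6-conjugate) addition of the primary hydroxyl to the alkyne carbon δ to the ketone (also the one bearing the cation-stabilising dienyl group), and protodeauration closes the pyran ring with no stereocentre changed.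

**Compound list**

1 | 3-[(tert-butyldiphenylsilyl)oxy]propanal | O=CCCO[Si](c1ccccc1)(c1ccccc1)C(C)(C)C | starting material
2 | pent-1-en-3-one | C=CC(=O)CC | starting material
3 | (2R)-2-{[(tert-butyldiphenylsilyl)oxy]methyl}-5-oxoheptanal | O=C[C@H](CCC(=O)CC)CO[Si](c1ccccc1)(c1ccccc1)C(C)(C)C | intermediate
4 | (4R)-4-{[(tert-butyldiphenylsilyl)oxy]methyl}-3-hydroxy-2-methylcyclohexan-1-one (aldol ketol, mixture at C-2 and C-3, not isolated) | CC1C(O)[C@@H](CO[Si](c2ccccc2)(c2ccccc2)C(C)(C)C)CCC1=O | intermediate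
5 | (4S)-4-{[(tert-butyldiphenylsilyl)oxy]methyl}-2-methylcyclohex-2-en-1-one | CC1=C[C@@H](CO[Si](c2ccccc2)(c2ccccc2)C(C)(C)C)CCC1=O | intermediate
6 | (2R,3R,4R)-4-{[(tert-butyldiphenylsilyl)oxy]methyl}-2,3-dihydroxy-2-methylcyclohexan-1-one | C1CC(=O)[C@](C)(O)[C@H](O)[C@H]1CO[Si](c2ccccc2)(c2ccccc2)C(C)(C)C | intermediate
7 | (3aR,4R,7aR)-4-{[(tert-butyldiphenylsilyl)oxy]methyl}-2,2,7a-trimethylhexahydro-1,3-benzodioxol-7-one | C1CC(=O)[C@](C)(OC(C)(C)O2)[C@H]2[C@H]1CO[Si](c3ccccc3)(c3ccccc3)C(C)(C)C | intermediate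
8 | (3aR,4R,7aR)-4-{[(tert-butyldiphenylsilyl)oxy]methyl}-2,2,7a-trimethyl-3a,7a-dihydro-1,3-benzodioxol-7(4H)-one | C1=CC(=O)[C@](C)(OC(C)(C)O2)[C@H]2[C@H]1CO[Si](c3ccccc3)(c3ccccc3)C(C)(C)C | intermediate
9 | 5,6-epoxide of 8, oxirane oxygen anti to the silyloxymethyl group (major isomer drawn) | O1[C@@H]2[C@H]1C(=O)[C@](C)(OC(C)(C)O3)[C@H]3[C@H]2CO[Si](c4ccccc4)(c4ccccc4)C(C)(C)C | intermediate
10 | (3aR,4R,7aR)-4-{[(tert-butyldiphenylsilyl)oxy]methyl}-2,2,7a-trimethyltetrahydro-1,3-benzodioxole-5,7-dione | O=C1CC(=O)[C@](C)(OC(C)(C)O2)[C@H]2[C@H]1CO[Si](c3ccccc3)(c3ccccc3)C(C)(C)C | intermediate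
11 | (3aR,4R,7aR)-6-chloro-5-hydroxy-4-{[(tert-butyldiphenylsilyl)oxy]methyl}-2,2,7a-trimethyl-3a,7a-dihydro-1,3-benzodioxol-7(4H)-one | OC1=C(Cl)C(=O)[C@](C)(OC(C)(C)O2)[C@H]2[C@H]1CO[Si](c3ccccc3)(c3ccccc3)C(C)(C)C | intermediate
12 | (3aR,4R,7aR)-6-chloro-4-{[(tert-butyldiphenylsilyl)oxy]methyl}-2,2,7a-trimethyl-7-oxo-3a,4,7,7a-tetrahydro-1,3-benzodioxol-5-yl trifluoromethanesulfonate | FC(F)(F)S(=O)(=O)OC1=C(Cl)C(=O)[C@](C)(OC(C)(C)O2)[C@H]2[C@H]1CO[Si](c3ccccc3)(c3ccccc3)C(C)(C)C | intermediate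
13 | (4R)-4-benzyl-1,3-oxazolidin-2-one | O=C1N[C@H](Cc2ccccc2)CO1 | starting material
14 | butanoyl chloride | CCCC(=O)Cl | starting material
15 | lithium (4R)-4-benzyl-2-oxo-1,3-oxazolidin-3-ide (not isolated) | [Li+].O=C1[N-][C@H](Cc2ccccc2)CO1 | intermediate
16 | (4R)-4-benzyl-3-butanoyl-1,3-oxazolidin-2-one | CCCC(=O)N1[C@H](Cc2ccccc2)COC1=O | intermediate
17 | sodium (1Z)-1-[(4R)-4-benzyl-2-oxo-1,3-oxazolidin-3-yl]but-1-en-1-olate (not isolated) | [Na+].CC/C=C(\[O-])N1[C@H](Cc2ccccc2)COC1=O | intermediate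
18 | (4R)-4-benzyl-3-[(2R)-2-methylbutanoyl]-1,3-oxazolidin-2-one | CC[C@@H](C)C(=O)N1[C@H](Cc2ccccc2)COC1=O | intermediate
19 | (2R)-2-methylbutan-1-ol | CC[C@@H](C)CO | intermediate
20 | (2R)-2-methylbutanal (not isolated) | CC[C@@H](C)C=O | intermediate
21 | ethyl (2E,4R)-2,4-dimethylhex-2-enoate | CC[C@@H](C)/C=C(C)/C(=O)OCC | intermediate
22 | (2E,4R)-2,4-dimethylhex-2-en-1-ol | CC[C@@H](C)/C=C(C)/CO | intermediate
23 | (2E,4R)-2,4-dimethylhex-2-enal | CC[C@@H](C)/C=C(C)/C=O | intermediate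
24 | (1E,3E,5R)-1-iodo-3,5-dimethylhepta-1,3-diene | CC[C@@H](C)/C=C(C)/C=C/I | intermediate
25 | [(3E,5E,7R)-5,7-dimethylnona-3,5-dien-1-yn-1-yl]trimethylsilane | CC[C@@H](C)/C=C(C)/C=C/C#C[Si](C)(C)C | intermediate
26 | (3E,5E,7R)-5,7-dimethylnona-3,5-dien-1-yne | CC[C@@H](C)/C=C(C)/C=C/C#C | intermediate
27 | (3aR,4R,7aR)-6-chloro-5-[(3E,5E,7R)-5,7-dimethylnona-3,5-dien-1-yn-1-yl]-4-{[(tert-butyldiphenylsilyl)oxy]methyl}-2,2,7a-trimethyl-3a,7a-dihydro-1,3-benzodioxol-7(4H)-one | CC[C@@H](C)/C=C(C)/C=C/C#CC1=C(Cl)C(=O)[C@](C)(OC(C)(C)O2)[C@H]2[C@H]1CO[Si](c3ccccc3)(c3ccccc3)C(C)(C)C | intermediate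
28 | (4R,5R,6R)-4-{[(tert-butyldiphenylsilyl)oxy]methyl}-2-chloro-3-[(3E,5E,7R)-5,7-dimethylnona-3,5-dien-1-yn-1-yl]-5,6-dihydroxy-6-methylcyclohex-2-en-1-one | CC[C@@H](C)/C=C(C)/C=C/C#CC1=C(Cl)C(=O)[C@](C)(O)[C@H](O)[C@H]1CO[Si](c2ccccc2)(c2ccccc2)C(C)(C)C | intermediate
29 | (1R,2R,6R)-6-{[(tert-butyldiphenylsilyl)oxy]methyl}-4-chloro-5-[(3E,5E,7R)-5,7-dimethylnona-3,5-dien-1-yn-1-yl]-2-hydroxy-2-methyl-3-oxocyclohex-4-en-1-yl acetate | CC[C@@H](C)/C=C(C)/C=C/C#CC1=C(Cl)C(=O)[C@](C)(O)[C@H](OC(C)=O)[C@H]1CO[Si](c2ccccc2)(c2ccccc2)C(C)(C)C | intermediate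
30 | (1R,2R,6R)-4-chloro-5-[(3E,5E,7R)-5,7-dimethylnona-3,5-dien-1-yn-1-yl]-2-hydroxy-6-(hydroxymethyl)-2-methyl-3-oxocyclohex-4-en-1-yl acetate | CC[C@@H](C)/C=C(C)/C=C/C#CC1=C(Cl)C(=O)[C@](C)(O)[C@H](OC(C)=O)[C@H]1CO | intermediate
31 | (7R,8R,8aR)-5-chloro-3-[(1E,3E,5R)-3,5-dimethylhepta-1,3-dien-1-yl]-7-hydroxy-7-methyl-6-oxo-6,7,8,8a-tetrahydro-1H-isochromen-8-yl acetate | CC[C@@H](C)/C=C(C)/C=C/C1=CC2=C(Cl)C(=O)[C@](C)(O)[C@H](OC(C)=O)[C@H]2CO1 | target

**Step count**

Total steps: 23. Longest linear sequence: 14 (steps 1–9, then 19–23; the branch 10–18, then 19–23, is equally long).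

**Three steps most likely to fail, with fallbacks**

Step 7 (palladium-catalysed epoxy ketone to dione isomerisation on a hindered bicyclic substrate). The fallback sets out from 9 and comes back at 10. The epoxide is opened reductively at the Cα–O bond with SmI2 (THF/MeOH, −78 °C) to give the 5-hydroxy ketone (5-OH anti to the silyloxymethyl group) F1. F1 is then oxidised with Dess–Martin periodinane (NaHCO3, CH2Cl2, rt) to dione 10, so the isomerisation is replaced by a reduction–oxidation pair.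

Step 9 (regiochemistry of triflate formation; the bias between the two enolate oxygens is a prediction, and a wrong-way triflate would put the side chain on C-6). The fallback sets out from 8 and 26 and comes back at 31; it fixes the regiochemistry by conjugate addition and moves the chlorination to the end.
- Alkyne 26 is turned (n-BuLi, then ZnBr2, THF) into bromo[(3E,5E,7R)-5,7-dimethylnona-3,5-dien-1-yn-1-yl]zinc F2.
- F2 adds 1,4 to enone 8 in the presence of t-BuMe2SiOSO2CF3 (Et2O/THF, −40 °C) to give the tert-butyldimethylsilyl enol ether carrying the alkyne on the former β-carbon F3.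
- Saegusa–Ito oxidation (Pd(OAc)2, MeCN, rt) gives the chlorine-free ynenone acetonide F4.
- The operations of steps 20–23 (aqueous CF3CO2H; Ac2O/pyridine; HF·pyridine; AuCl(PPh3)/AgOSO2CF3) then give in turn the chlorine-free diol F5, the chlorine-free acetate F6, the chlorine-free hydroxy ynenone F7 and the 5-deschloro bicycle F8.
- N-chlorosuccinimide (MeCN, 0 °C) finally chlorinates C-5, the nucleophilic α-carbon of the push–pull dienone, to give 31. Selectivity over the side-chain diene is expected by analogy with C-5 halogenation of related azaphilones, but this is recalled rather than checked.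

Step 23 (gold cyclisation; 5-exo attack or side reactions of the dienyne are possible). The fallback sets out from 30 and comes back at 31. Et2NH (EtOH, 0 °C) adds 1,6 to the alkyne terminus to give the 3-(diethylamino) dienone (E/Z mixture at the new double bond) F9. Warming F9 with AcOH in toluene (50 °C) lets the primary hydroxyl add to the iminium-activated carbon in a 6-exo-trig intramolecular oxa-Michael addition and expel the amine, which gives 31 without a metal catalyst.

**Further compounds**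

F1 | step 7 | (3aR,4S,7aR)-4-{[(tert-butyldiphenylsilyl)oxy]methyl}-5-hydroxy-2,2,7a-trimethylhexahydro-1,3-benzodioxol-7-one (5-OH anti to the silyloxymethyl group) | O[C@@H]1CC(=O)[C@](C)(OC(C)(C)O2)[C@H]2[C@H]1CO[Si](c3ccccc3)(c3ccccc3)C(C)(C)C
F2 | step 9 | bromo[(3E,5E,7R)-5,7-dimethylnona-3,5-dien-1-yn-1-yl]zinc | CC[C@@H](C)/C=C(C)/C=C/C#C[Zn]Br
F3 | step 9 | tert-butyldimethylsilyl enol ether of the 1,4-adduct of 26 and 8 (alkynyl anti to the silyloxymethyl group) | CC[C@@H](C)/C=C(C)/C=C/C#C[C@@H]1C=C(O[Si](C)(C)C(C)(C)C)[C@](C)(OC(C)(C)O2)[C@H]2[C@H]1CO[Si](c3ccccc3)(c3ccccc3)C(C)(C)C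
F4 | step 9 | chlorine-free analogue of 27 | CC[C@@H](C)/C=C(C)/C=C/C#CC1=CC(=O)[C@](C)(OC(C)(C)O2)[C@H]2[C@H]1CO[Si](c3ccccc3)(c3ccccc3)C(C)(C)C
F5 | step 9 | chlorine-free analogue of 28 | CC[C@@H](C)/C=C(C)/C=C/C#CC1=CC(=O)[C@](C)(O)[C@H](O)[C@H]1CO[Si](c2ccccc2)(c2ccccc2)C(C)(C)C
F6 | step 9 | chlorine-free analogue of 29 | CC[C@@H](C)/C=C(C)/C=C/C#CC1=CC(=O)[C@](C)(O)[C@H](OC(C)=O)[C@H]1CO[Si](c2ccccc2)(c2ccccc2)C(C)(C)C
F7 | step 9 | chlorine-free analogue of 30 | CC[C@@H](C)/C=C(C)/C=C/C#CC1=CC(=O)[C@](C)(O)[C@H](OC(C)=O)[C@H]1CO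
F8 | step 9 | (7R,8R,8aR)-3-[(1E,3E,5R)-3,5-dimethylhepta-1,3-dien-1-yl]-7-hydroxy-7-methyl-6-oxo-6,7,8,8a-tetrahydro-1H-isochromen-8-yl acetate (5-deschloro target) | CC[C@@H](C)/C=C(C)/C=C/C1=CC2=CC(=O)[C@](C)(O)[C@H](OC(C)=O)[C@H]2CO1
F9 | step 23 | (1R,2R,6R)-4-chloro-5-[(3E,5E,7R)-2-(diethylamino)-5,7-dimethylnona-1,3,5-trien-1-yl]-2-hydroxy-6-(hydroxymethyl)-2-methyl-3-oxocyclohex-4-en-1-yl acetate (E/Z mixture at C-1 of the trienyl chain) | CC[C@@H](C)/C=C(C)/C=C/C(N(CC)CC)=CC1=C(Cl)C(=O)[C@](C)(O)[C@H](OC(C)=O)[C@H]1CO
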